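**Retrosynthetic overview**

1. Licoriphenone (21) is cut at the aryl–carbonyl bond of the deoxybenzoin. Ring A comes as the aryllithium of MOM-protected 4-bromoresorcinol, ring B as the Weinreb amide of its arylacetic acid.
2. The strategy rests on ring B: C2' carries the only free hydroxyl, C4' and C6' carry methyl ethers, C3' is unsubstituted, the C5' prenyl group sits between the two methoxy groups, and the C1' CH2 chain is next to the hydroxyl. A cyclobutenone/ynol ether benzannulation gives exactly this pattern, so ring B is built from cyclobutenone 9 and methoxyethyne (3), forming C2'–C3', C4'–C5' and C1'–C2' in one operation.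
3. Cyclobutenone 9 comes from a ketene–ynol ether [2+2] between the ketene of methyl 4-chloro-4-oxobutanoate and the prenylated ynol ether 6. Both ynol ethers derive from chloroacetaldehyde dimethyl acetal.
4. Ring order: ring B is made (step 4) and ring A is bought; they are joined in step 8 and unmasked in step 9.

Key step: step 4

Remark on the chemistry: the target has no stereocentre. Compounds 9, 11 and 13 are racemic and their sp3 centres vanish on aromatisation, so no stereocontrol is needed. Primed locants refer to ring B.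

**Route**

Step 1
Reactants: 1 chloroacetaldehyde dimethyl acetal (2-chloro-1,1-dimethoxyethane)
Product: 3 methoxyethyne, via sodium methoxyacetylide 2 (not isolated)
Conditions: NaNH2 (3 equiv), liq. NH3, −33 °C; evaporate NH3; cold sat. aq NH4Cl, −20 → 0 °C; distil into a cold receiver and keep as a cold stock solution
Reagents that add atoms: none
Why: Excess NaNH2 effects two successive β-eliminations (methanol, then HCl) and deprotonates the alkyne, so the ynol ether is held as its sodium acetylide until the cold protic quench (classical elimination route to alkoxyacetylenes).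

Step 2
Reactants: 3 methoxyethyne; 4 prenyl bromide (1-bromo-3-methylbut-2-ene)
Product: 6 1-methoxy-5-methylhex-4-en-1-yne, via lithium methoxyacetylide 5 (not isolated)
Conditions: n-BuLi, THF, −78 °C; then 4, DMPU, −78 → 0 °C
Reagents that add atoms: none
Why: The lithium acetylide is alkylated by SN2 displacement at the unhindered primary allylic carbon of prenyl bromide, with DMPU raising its nucleophilicity; the ynol ether is stable to base and no acid is present.

Step 3
Reactants: 6 1-methoxy-5-methylhex-4-en-1-yne; 7 methyl 4-chloro-4-oxobutanoate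
Product: 9 methyl 2-[2-methoxy-3-(3-methylbut-2-enyl)-4-oxocyclobut-2-en-1-yl]acetate (racemic), via ketene methyl 4-oxobut-3-enoate 8 (not isolated)
Conditions: Et3N, CH2Cl2, slow addition of 7 (syringe pump), 0 °C → rt
Reagents that add atoms: none
Why: Et3N dehydrochlorinates the acid chloride to ketene 8 at low stationary concentration, and 8 undergoes a [2+2] cycloaddition with the electron-rich ynol ether in which the ketene carbonyl carbon bonds to the nucleophilic, prenyl-bearing alkyne carbon, giving the 3-methoxycyclobutenone (a vinylogous ester) as one regioisomer; the C4 stereocentre forms without control and is erased in step 4.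

Step 4
Reactants: 9 methyl 2-[2-methoxy-3-(3-methylbut-2-enyl)-4-oxocyclobut-2-en-1-yl]acetate; 3 methoxyethyne
Product: 14 methyl 2-[2-hydroxy-4,6-dimethoxy-5-(3-methylbut-2-enyl)phenyl]acetate, via vinylketene 10 (not isolated), via 4-vinylcyclobutenone 11 (not isolated), via dienylketene 12 (not isolated), via cyclohexa-2,4-dienone 13 (not isolated)
Conditions: 3 (4 equiv), toluene, sealed tube, 80 °C then 110 °C
Reagents that add atoms: none
Why: Heating opens cyclobutenone 9 by a conrotatory 4π electrocyclic reaction, the C4 side chain rotating outward, to vinylketene 10; its ketene C=C adds methoxyethyne in a [2+2] to give 4-vinylcyclobutenone 11, which opens again (4π) to dienylketene 12. Ring B then closes by a thermally allowed disrotatory 6π electrocyclisation that forms C1'–C2' (six-membered carbocycle) to give cyclohexadienone 13, and enolisation delivers phenol 14. This is the Danheiser benzannulation of a cyclobutenone with an alkoxyalkyne. No stereocentre survives, since the sp3 centres of 9, 11 and 13 disappear on aromatisation. The step needs regiocontrol in the ketene–alkyne [2+2], and the polarised ynol ether provides it: its unsubstituted, nucleophilic carbon bonds to the electrophilic ketene carbonyl carbon, so C3' carries H and C4' carries OMe. The former ketene carbonyl becomes the single free hydroxyl at C2', while the C4' and C6' methoxy groups and the C5' prenyl group arrive already in place.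

Step 5
Reactants: 14 methyl 2-[2-hydroxy-4,6-dimethoxy-5-(3-methylbut-2-enyl)phenyl]acetate
Product: 15 methyl 2-[4,6-dimethoxy-2-(methoxymethoxy)-5-(3-methylbut-2-enyl)phenyl]acetate
Conditions: MOMCl, i-Pr2NEt, CH2Cl2, 0 °C → rt
Reagents that add atoms: chloromethyl methyl ether (MOMCl), COCCl
Why: Williamson-type O-alkylation of the phenol by the reactive α-chloro ether under a hindered amine base, conditions too mild to trigger lactonisation onto the neighbouring ester.

Step 6
Reactants: 15 methyl 2-[4,6-dimethoxy-2-(methoxymethoxy)-5-(3-methylbut-2-enyl)phenyl]acetate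
Product: 16 2-[4,6-dimethoxy-2-(methoxymethoxy)-5-(3-methylbut-2-enyl)phenyl]-N-methoxy-N-methylacetamide
Conditions: MeNH(OMe)·HCl (1.5 equiv), i-PrMgCl (3 equiv), THF, −20 → 0 °C
Reagents that add atoms: N,O-dimethylhydroxylamine hydrochloride, CNOC.Cl
Why: Weinreb amidation, in which the chloromagnesium amide made from MeNH(OMe)·HCl and i-PrMgCl attacks the methyl ester at low temperature while the MOM acetal and the prenyl alkene are inert.

Step 7
Reactants: 17 4-bromoresorcinol (4-bromobenzene-1,3-diol)
Product: 18 1-bromo-2,4-bis(methoxymethoxy)benzene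
Conditions: MOMCl (2.5 equiv), i-Pr2NEt, CH2Cl2, 0 °C → rt
Reagents that add atoms: chloromethyl methyl ether (MOMCl), COCCl
Why: Both phenols are alkylated by MOMCl under amine base (Williamson-type acetal formation) and the aryl bromide is untouched.

Step 8
Reactants: 18 1-bromo-2,4-bis(methoxymethoxy)benzene; 16 2-[4,6-dimethoxy-2-(methoxymethoxy)-5-(3-methylbut-2-enyl)phenyl]-N-methoxy-N-methylacetamide
Product: 20 1-[2,4-bis(methoxymethoxy)phenyl]-2-[4,6-dimethoxy-2-(methoxymethoxy)-5-(3-methylbut-2-enyl)phenyl]ethanone, via [2,4-bis(methoxymethoxy)phenyl]lithium 19 (not isolated)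
Conditions: 18 (1.3 equiv), n-BuLi (1.25 equiv), THF, −78 °C; then 16, −78 → −20 °C; sat. aq NH4Cl
Reagents that add atoms: none
Why: Bromine–lithium exchange gives an aryllithium stabilised by the ortho MOM oxygen, and its addition to the Weinreb amide stops at the chelated tetrahedral adduct, so the ketone is released only on work-up (Weinreb ketone synthesis).

Step 9
Reactants: 20 1-[2,4-bis(methoxymethoxy)phenyl]-2-[4,6-dimethoxy-2-(methoxymethoxy)-5-(3-methylbut-2-enyl)phenyl]ethanone
Product: 21 licoriphenone, 1-(2,4-dihydroxyphenyl)-2-[2-hydroxy-4,6-dimethoxy-5-(3-methylbut-2-enyl)phenyl]ethanone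
Conditions: 3 M aq HCl/MeOH (1:5), rt → 40 °C; NaHCO3 quench
Reagents that add atoms: none
Why: Acid-catalysed transacetalisation of the three aryl MOM ethers with methanol frees the phenols; the prenyl group lies between two methyl ethers and cannot close to a chroman, and the electron-rich 2,4-dihydroxyaryl ketone is a poor electrophile, which should slow cyclodehydration by the C2' hydroxyl under these mild conditions.

**Compound list**

1 | chloroacetaldehyde dimethyl acetal (2-chloro-1,1-dimethoxyethane) | COC(CCl)OC | starting material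
2 | sodium methoxyacetylide (not isolated) | [Na+].[C-]#COC | intermediate
3 | methoxyethyne | C#COC | intermediate
4 | prenyl bromide (1-bromo-3-methylbut-2-ene) | CC(C)=CCBr | starting material
5 | lithium methoxyacetylide (not isolated) | [Li]C#COC | intermediate
6 | 1-methoxy-5-methylhex-4-en-1-yne | COC#CCC=C(C)C | intermediate
7 | methyl 4-chloro-4-oxobutanoate | COC(=O)CCC(=O)Cl | starting material
8 | methyl 4-oxobut-3-enoate (ketene, not isolated) | COC(=O)CC=C=O | intermediate
9 | methyl 2-[2-methoxy-3-(3-methylbut-2-enyl)-4-oxocyclobut-2-en-1-yl]acetate (racemic) | COC1=C(CC=C(C)C)C(=O)C1CC(=O)OC | intermediate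
10 | methyl (3Z)-4-methoxy-8-methyl-5-(oxomethylidene)nona-3,7-dienoate (vinylketene, not isolated) | O=C=C(CC=C(C)C)/C(OC)=C/CC(=O)OC | intermediate
11 | methyl (3Z)-4-methoxy-4-[2-methoxy-1-(3-methylbut-2-enyl)-4-oxocyclobut-2-en-1-yl]but-3-enoate (racemic 4-vinylcyclobutenone, not isolated) | O=C1C=C(OC)C1(CC=C(C)C)/C(OC)=C/CC(=O)OC | intermediate
12 | methyl (3Z,5E)-4,6-dimethoxy-5-(3-methylbut-2-enyl)-8-oxoocta-3,5,7-trienoate (dienylketene, not isolated) | O=C=C/C(OC)=C(CC=C(C)C)\C(OC)=C\CC(=O)OC | intermediate
13 | methyl 2-[2,4-dimethoxy-3-(3-methylbut-2-enyl)-6-oxocyclohexa-2,4-dien-1-yl]acetate (racemic, not isolated) | O=C1C=C(OC)C(CC=C(C)C)=C(OC)C1CC(=O)OC | intermediate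
14 | methyl 2-[2-hydroxy-4,6-dimethoxy-5-(3-methylbut-2-enyl)phenyl]acetate | COc1cc(O)c(CC(=O)OC)c(OC)c1CC=C(C)C | intermediate
15 | methyl 2-[4,6-dimethoxy-2-(methoxymethoxy)-5-(3-methylbut-2-enyl)phenyl]acetate | COCOc1cc(OC)c(CC=C(C)C)c(OC)c1CC(=O)OC | intermediate
16 | 2-[4,6-dimethoxy-2-(methoxymethoxy)-5-(3-methylbut-2-enyl)phenyl]-N-methoxy-N-methylacetamide | COCOc1cc(OC)c(CC=C(C)C)c(OC)c1CC(=O)N(C)OC | intermediate
17 | 4-bromoresorcinol (4-bromobenzene-1,3-diol) | Oc1ccc(Br)c(O)c1 | starting material
18 | 1-bromo-2,4-bis(methoxymethoxy)benzene | COCOc1ccc(Br)c(OCOC)c1 | intermediate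
19 | [2,4-bis(methoxymethoxy)phenyl]lithium (not isolated) | [Li]c1ccc(OCOC)cc1OCOC | intermediate
20 | 1-[2,4-bis(methoxymethoxy)phenyl]-2-[4,6-dimethoxy-2-(methoxymethoxy)-5-(3-methylbut-2-enyl)phenyl]ethanone | COCOc1ccc(C(=O)Cc2c(OCOC)cc(OC)c(CC=C(C)C)c2OC)c(OCOC)c1 | intermediate
21 | licoriphenone, 1-(2,4-dihydroxyphenyl)-2-[2-hydroxy-4,6-dimethoxy-5-(3-methylbut-2-enyl)phenyl]ethanone | COc1cc(O)c(CC(=O)c2ccc(O)cc2O)c(OC)c1CC=C(C)C | target

**Count**

Total steps: 9. Longest linear sequence: 8 steps (1, 2, 3, 4, 5, 6, 8, 9); step 7 is a one-step side branch.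

**Steps most likely to fail**

Step 4 (benzannulation). Vinylketene 10 may dimerise, or acylate the phenol of 14, faster than it captures methoxyethyne, which is volatile and prone to oligomerisation; 14 may also lactonise onto its ester at 110 °C. A short K2CO3/MeOH treatment of the crude mixture would methanolyse such aryl esters and reopen the lactone. If ring B cannot be obtained this way, it would be assembled by directed metalation. This fallback sets out from prenyl bromide 4 and one further commercial material and returns to the route at 15.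
- 3,5-Dimethoxyphenol F1 is silylated (i-Pr3SiCl, imidazole, DMF) to (3,5-dimethoxyphenoxy)tri(propan-2-yl)silane F2.
- n-BuLi (THF, 0 °C) should lithiate between the two methoxy groups, the bulky and weakly directing silyl ether shielding its own ortho positions, to give [2,6-dimethoxy-4-(triisopropylsilyloxy)phenyl]lithium F3.
- F3 is alkylated by 4 to [3,5-dimethoxy-4-(3-methylbut-2-enyl)phenoxy]tri(propan-2-yl)silane F4, and Bu4NF (THF) frees 3,5-dimethoxy-4-(3-methylbut-2-enyl)phenol F5.
- Magnesium-mediated ortho-formylation (MgCl2, Et3N, paraformaldehyde, MeCN, reflux; the two ortho positions are equivalent) gives 2-hydroxy-4,6-dimethoxy-5-(3-methylbut-2-enyl)benzaldehyde F6.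
- MOMCl/i-Pr2NEt gives 4,6-dimethoxy-2-(methoxymethoxy)-5-(3-methylbut-2-enyl)benzaldehyde F7.
- Wittig methoxymethylenation ([Ph3PCH2OMe]Cl, KOt-Bu, THF, 0 °C) gives 1,3-dimethoxy-5-(methoxymethoxy)-4-(2-methoxyethenyl)-2-(3-methylbut-2-enyl)benzene F8 as an E/Z mixture.
- Oxidation of the enol ether with pyridinium chlorochromate (C5H5NH[CrO3Cl], NaOAc-buffered, CH2Cl2) converts it into methyl ester 15.

Step 3 (ketene–ynol ether [2+2]). Ketene 8 may be consumed by dimerisation or amine-promoted oligomerisation before it meets the internal ynol ether 6, and the amine hydrochloride may hydrate 6. The fallback makes the same ketene without amine, setting out from 7 and returning at 9. α-Bromination of the acid chloride (NBS, catalytic HBr, SOCl2, 70 °C; Hell–Volhard–Zelinsky-type) gives methyl 3-bromo-4-chloro-4-oxobutanoate F9 (racemic). Reductive dehalogenation with zinc–copper couple (Zn/Cu) in Et2O/DME in the presence of 6 then releases 8, which is trapped as cyclobutenone 9.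

Step 9 (global deprotection). Under the acid needed to remove the last MOM group, the C2' hydroxyl may add to the ketone and lose water (closure to a 2-arylbenzofuran), or HCl/MeOH may add across the prenyl alkene. The fallback replaces all three MOM groups by allyl ethers cleaved under neutral conditions; it sets out from 14 and 17 and returns at 21.
- 14 with allyl bromide/K2CO3 (acetone) gives methyl 2-[4,6-dimethoxy-5-(3-methylbut-2-enyl)-2-(prop-2-enyloxy)phenyl]acetate F10.
- MeNH(OMe)·HCl/i-PrMgCl converts F10 into 2-[4,6-dimethoxy-5-(3-methylbut-2-enyl)-2-(prop-2-enyloxy)phenyl]-N-methoxy-N-methylacetamide F11.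
- 17 with allyl bromide/K2CO3 gives 1-bromo-2,4-bis(prop-2-enyloxy)benzene F12.
- Bromine–lithium exchange (n-BuLi, THF, −78 °C) gives [2,4-bis(prop-2-enyloxy)phenyl]lithium F13, which is trapped at −78 °C by F11 to give 1-[2,4-bis(prop-2-enyloxy)phenyl]-2-[4,6-dimethoxy-5-(3-methylbut-2-enyl)-2-(prop-2-enyloxy)phenyl]ethanone F14.
- Catalytic Pd(PPh3)4 (zerovalent palladium) with morpholine in THF at rt removes the three allyl groups and gives 21.

**Further compounds**

F1 | step 4 | 3,5-dimethoxyphenol | COc1cc(O)cc(OC)c1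
F2 | step 4 | (3,5-dimethoxyphenoxy)tri(propan-2-yl)silane | COc1cc(O[Si](C(C)C)(C(C)C)C(C)C)cc(OC)c1
F3 | step 4 | [2,6-dimethoxy-4-(triisopropylsilyloxy)phenyl]lithium | [Li]c1c(OC)cc(O[Si](C(C)C)(C(C)C)C(C)C)cc1OC
F4 | step 4 | [3,5-dimethoxy-4-(3-methylbut-2-enyl)phenoxy]tri(propan-2-yl)silane | COc1cc(O[Si](C(C)C)(C(C)C)C(C)C)cc(OC)c1CC=C(C)C
F5 | step 4 | 3,5-dimethoxy-4-(3-methylbut-2-enyl)phenol | COc1cc(O)cc(OC)c1CC=C(C)C
F6 | step 4 | 2-hydroxy-4,6-dimethoxy-5-(3-methylbut-2-enyl)benzaldehyde | COc1cc(O)c(C=O)c(OC)c1CC=C(C)C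
F7 | step 4 | 4,6-dimethoxy-2-(methoxymethoxy)-5-(3-methylbut-2-enyl)benzaldehyde | COCOc1cc(OC)c(CC=C(C)C)c(OC)c1C=O
F8 | step 4 | 1,3-dimethoxy-5-(methoxymethoxy)-4-(2-methoxyethenyl)-2-(3-methylbut-2-enyl)benzene (E/Z mixture) | COCOc1cc(OC)c(CC=C(C)C)c(OC)c1C=COC
F9 | step 3 | methyl 3-bromo-4-chloro-4-oxobutanoate (racemic) | COC(=O)CC(Br)C(Cl)=O
F10 | step 9 | methyl 2-[4,6-dimethoxy-5-(3-methylbut-2-enyl)-2-(prop-2-enyloxy)phenyl]acetate | C=CCOc1cc(OC)c(CC=C(C)C)c(OC)c1CC(=O)OC
F11 | step 9 | 2-[4,6-dimethoxy-5-(3-methylbut-2-enyl)-2-(prop-2-enyloxy)phenyl]-N-methoxy-N-methylacetamide | C=CCOc1cc(OC)c(CC=C(C)C)c(OC)c1CC(=O)N(C)OC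
F12 | step 9 | 1-bromo-2,4-bis(prop-2-enyloxy)benzene | C=CCOc1ccc(Br)c(OCC=C)c1
F13 | step 9 | [2,4-bis(prop-2-enyloxy)phenyl]lithium | [Li]c1ccc(OCC=C)cc1OCC=C
F14 | step 9 | 1-[2,4-bis(prop-2-enyloxy)phenyl]-2-[4,6-dimethoxy-5-(3-methylbut-2-enyl)-2-(prop-2-enyloxy)phenyl]ethanone | C=CCOc1ccc(C(=O)Cc2c(OCC=C)cc(OC)c(CC=C(C)C)c2OC)c(OCC=C)c1
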